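## Retrosynthetic overview
1. Cut the C6(aryl)–C(=O) bond: a light-driven O→C 1,3-acyl shift of the 5-O-acyl chromene. The β-hydroxy ketone is prone to dehydration and retro-aldol cleavage, so it appears only in the last step, which is neutral and reagent-free.
2. Cut the ester C–O bond: chromen-5-ol plus (S)-3-hydroxy-3-phenylpropanoic acid. The acid is bought with the only stereocentre, which no later step touches.
3. Cut the pyran ring (C4–C4a and O1–C2): 5-methoxyresorcinol plus prenal, a formal [3+3] annulation.
4. Ring order: both benzene rings are bought. The pyran is the only ring built, and it is built first (step 1).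

Assumption: (S)-3-hydroxy-3-phenylpropanoic acid (≥98 % ee) is taken as a catalogue chemical; the target carbinol is S (OH > Ph > CH2C=O > H), the same descriptor and spatial arrangement as in this acid.

## Route

Step 1
Reactants: 1 5-methoxyresorcinol (5-methoxybenzene-1,3-diol); 2 3-methylbut-2-enal (prenal)
Product: 4 chromenol 7-methoxy-2,2-dimethyl-2H-chromen-5-ol, via o-quinone methide 3 (not isolated)
Conditions: 1 (1.2 equiv), 2 (1.0 equiv), ethylenediammonium diacetate (10 mol %), toluene, Dean–Stark reflux, 8 h
Reagents that add atoms: none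
Why: Formal [3+3] chromenylation, in which Knoevenagel-type C-alkylation at the carbon between the two hydroxyls and loss of water give o-quinone methide 3, whose oxa-6π electrocyclisation onto either (equivalent) oxygen gives the same chromenol; no stereocentre is formed.

Step 2
Reactants: 4 chromenol 7-methoxy-2,2-dimethyl-2H-chromen-5-ol; 5 (S)-3-hydroxy-3-phenylpropanoic acid
Product: 7 aryl ester 7-methoxy-2,2-dimethyl-2H-chromen-5-yl (3S)-3-hydroxy-3-phenylpropanoate, via O-acylisourea 6 (not isolated)
Conditions: DCC (1.1 equiv), DMAP (10 mol %), CH2Cl2, 0 °C; 5 added over 2 h to 4 (1.3 equiv)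
Reagents that add atoms: none
Why: Steglich esterification, in which O-acylisourea 6 is kept dilute and DMAP relays its acyl group to the excess, more acidic phenol rather than to the hindered secondary benzylic alcohol (unprotected β-hydroxy acids are routinely made into active esters and thioesters this way); the stereocentre bought in 5 is not touched.

Step 3
Reactants: 7 aryl ester 7-methoxy-2,2-dimethyl-2H-chromen-5-yl (3S)-3-hydroxy-3-phenylpropanoate
Product: 10 (3S)-3-hydroxy-1-(5-hydroxy-7-methoxy-2,2-dimethyl-2H-chromen-6-yl)-3-phenylpropan-1-one, via caged acyl/aryloxyl radical pair 8 (not isolated), via 6-acylcyclohexa-2,4-dienone 9 (not isolated)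
Conditions: hν (310 nm + 450 nm LEDs), degassed cyclohexane/EtOAc 9:1 (5 mM), FEP flow coil, 30 °C, tR ca. 40 min
Reagents that add atoms: none
Why: Proposed new method: a two-colour photo-Fries 1,3-acyl shift on a photochromic 2H-chromen-5-yl ester that carries a free, enantiopure β-hydroxyacyl group, neither feature having been shown before; 310 nm excitation cleaves the ArO–C(=O) bond from S1 to the singlet caged pair 8, which recombines at C6 (the only free ortho carbon, C4a being blocked) to dienone 9, and 9 enolises to the chelated ketone 10, a photostable sink because of its ultrafast excited-state proton transfer; the competing electrocyclic opening of the pyran is a reversible, energy-wasting channel that is emptied thermally at 30 °C and by 450 nm bleaching of the coloured open form; the primary-alkyl acyl radical loses CO orders of magnitude more slowly than the cage collapses, and the carbinol carbon is never a radical or enolisable centre, so the S configuration carries over unchanged; the closest known reaction type is the photo-Fries rearrangement of simple alkoxyphenyl and naphthyl esters to o-hydroxyaryl ketones.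

## Compound list
1 | 5-methoxyresorcinol (5-methoxybenzene-1,3-diol) | COc1cc(O)cc(O)c1 | starting material
2 | 3-methylbut-2-enal (prenal) | CC(C)=CC=O | starting material
3 | 5-hydroxy-3-methoxy-6-(3-methylbut-2-en-1-ylidene)cyclohexa-2,4-dien-1-one (o-quinone methide) | COC1=CC(=O)C(=CC=C(C)C)C(O)=C1 | intermediate
4 | 7-methoxy-2,2-dimethyl-2H-chromen-5-ol | COc1cc(O)c2C=CC(C)(C)Oc2c1 | intermediate
5 | (S)-3-hydroxy-3-phenylpropanoic acid | OC(=O)C[C@H](O)c1ccccc1 | starting material
6 | O-[(3S)-3-hydroxy-3-phenylpropanoyl]-N,N'-dicyclohexylisourea | O=C(C[C@H](O)c1ccccc1)OC(=NC1CCCCC1)NC1CCCCC1 | intermediate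
7 | 7-methoxy-2,2-dimethyl-2H-chromen-5-yl (3S)-3-hydroxy-3-phenylpropanoate | COc1cc(OC(=O)C[C@H](O)c2ccccc2)c2C=CC(C)(C)Oc2c1 | intermediate
8 | geminate pair of the 7-methoxy-2,2-dimethyl-2H-chromen-5-yloxyl radical and the (3S)-3-hydroxy-3-phenylpropanoyl radical | COc1cc([O])c2C=CC(C)(C)Oc2c1.O=[C]C[C@H](O)c1ccccc1 | intermediate
9 | 6-[(3S)-3-hydroxy-3-phenylpropanoyl]-7-methoxy-2,2-dimethyl-2H-chromen-5(6H)-one (keto tautomer of 10, C6 unassigned and transient) | COC1=CC2=C(C=CC(C)(C)O2)C(=O)C1C(=O)C[C@H](O)c1ccccc1 | intermediate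
10 | (3S)-3-hydroxy-1-(5-hydroxy-7-methoxy-2,2-dimethyl-2H-chromen-6-yl)-3-phenylpropan-1-one | COc1cc2c(c(O)c1C(=O)C[C@H](O)c1ccccc1)C=CC(C)(C)O2 | target

## Step count and risks
Total steps: 3. Longest linear sequence: 3 (1 → 4 → 7 → 10).

**Risk 1: step 3 (the proposed new step).**
- Pyran opening may outrun O–acyl homolysis, which would lower the quantum yield.
- Part of the acyl group may shift to the para carbon C8. That isomer is non-chelated, much more polar and separable.
- Cage escape returns 4, which can be recycled.
- The open form may drain by an H-shift to a Z-dienylphenol, which re-closes to the chromene on gentle warming.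

The fallback is known chemistry: directed ortho-metalation followed by a Weinreb ketone synthesis. It sets out from 4 and 5 and comes back at 10. Compound 4 is protected (MOMCl, i-Pr2NEt, CH2Cl2) as 7-methoxy-5-(methoxymethoxy)-2,2-dimethyl-2H-chromene F1. n-BuLi/TMEDA in THF at 0 °C metalates F1 between the OMOM and OMe groups to give 6-lithio-7-methoxy-5-(methoxymethoxy)-2,2-dimethyl-2H-chromene F2. In parallel, 5 is coupled with MeNHOMe·HCl (EDC, HOBt, N-methylmorpholine) to (S)-3-hydroxy-N-methoxy-N-methyl-3-phenylpropanamide F3. F3 is silylated (TBSCl, imidazole, DMF) to (S)-3-(tert-butyldimethylsilyloxy)-N-methoxy-N-methyl-3-phenylpropanamide F4. F2 adds to F4 at −78 °C, and an NH4Cl quench gives (3S)-3-(tert-butyldimethylsilyloxy)-1-[7-methoxy-5-(methoxymethoxy)-2,2-dimethyl-2H-chromen-6-yl]-3-phenylpropan-1-one F5. Catalytic HCl in MeOH (AcCl 0.2 equiv, 0 °C to rt) removes the MOM group, which is labile because it sits ortho to the carbonyl, together with the silyl ether, and this gives 10.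

**Risk 2: step 2.**
- Acid 5 may acylate itself to oligoesters.
- 5 may close to the β-lactone.
- O-acylisourea 6 may rearrange to an N-acylurea.

The fallback is a protecting-group route that sets out from 5 and comes back at 7. TBSCl (2.2 equiv) and imidazole in DMF give tert-butyldimethylsilyl (S)-3-(tert-butyldimethylsilyloxy)-3-phenylpropanoate F6. K2CO3 in aqueous MeOH/THF cleaves only the silyl ester, giving (S)-3-(tert-butyldimethylsilyloxy)-3-phenylpropanoic acid F7. DCC/DMAP coupling with 4 gives 7-methoxy-2,2-dimethyl-2H-chromen-5-yl (3S)-3-(tert-butyldimethylsilyloxy)-3-phenylpropanoate F8. HF·pyridine in THF/pyridine at 0 °C frees 7 without touching the aryl ester or the chromene.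

**Risk 3: step 1.**
- C-attack next to the methoxy group would give the 7-hydroxy-5-methoxy regioisomer.
- A second annulation can occur on the remaining phenol.

The fallback separates C–C bond formation from ring closure. It sets out from 1 and comes back at 3, and hence at 4. The resorcinolate dianion is C-prenylated at the carbon between the two oxyanions (prenyl bromide, aq KOH, 0 °C) to give 5-methoxy-2-(3-methylbut-2-en-1-yl)benzene-1,3-diol F9. F9 is symmetric, so it is easily recognised and purified. DDQ (1.05 equiv, toluene, rt) abstracts the benzylic hydride to give o-quinone methide 3, which closes to 4.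

## Further compounds
F1 | step 3 | 7-methoxy-5-(methoxymethoxy)-2,2-dimethyl-2H-chromene | COCOc1cc(OC)cc2OC(C)(C)C=Cc12
F2 | step 3 | 6-lithio-7-methoxy-5-(methoxymethoxy)-2,2-dimethyl-2H-chromene | COCOc1c([Li])c(OC)cc2OC(C)(C)C=Cc12
F3 | step 3 | (S)-3-hydroxy-N-methoxy-N-methyl-3-phenylpropanamide | CON(C)C(=O)C[C@H](O)c1ccccc1
F4 | step 3 | (S)-3-(tert-butyldimethylsilyloxy)-N-methoxy-N-methyl-3-phenylpropanamide | CON(C)C(=O)C[C@H](O[Si](C)(C)C(C)(C)C)c1ccccc1
F5 | step 3 | (3S)-3-(tert-butyldimethylsilyloxy)-1-[7-methoxy-5-(methoxymethoxy)-2,2-dimethyl-2H-chromen-6-yl]-3-phenylpropan-1-one | COCOc1c(C(=O)C[C@H](O[Si](C)(C)C(C)(C)C)c2ccccc2)c(OC)cc2OC(C)(C)C=Cc12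
F6 | step 2 | tert-butyldimethylsilyl (S)-3-(tert-butyldimethylsilyloxy)-3-phenylpropanoate | CC(C)(C)[Si](C)(C)OC(=O)C[C@H](O[Si](C)(C)C(C)(C)C)c1ccccc1
F7 | step 2 | (S)-3-(tert-butyldimethylsilyloxy)-3-phenylpropanoic acid | OC(=O)C[C@H](O[Si](C)(C)C(C)(C)C)c1ccccc1
F8 | step 2 | 7-methoxy-2,2-dimethyl-2H-chromen-5-yl (3S)-3-(tert-butyldimethylsilyloxy)-3-phenylpropanoate | COc1cc(OC(=O)C[C@H](O[Si](C)(C)C(C)(C)C)c2ccccc2)c2C=CC(C)(C)Oc2c1
F9 | step 1 | 5-methoxy-2-(3-methylbut-2-en-1-yl)benzene-1,3-diol | COc1cc(O)c(CC=C(C)C)c(O)c1
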